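**Retrosynthetic overview**
1. Nucleophile: acylphloroglucinol 3 is cut at the aryl–C(=O) bond, giving phloroglucinol (1) and 9-phenylnonanoic acid (2).
2. Electrophile: flavan-4-ol 5 comes from (2S)-liquiritigenin (4) by C4=O → C4–OH. Compound 4 already contains rings A, B and C and the C2 stereocentre.
3. Key disconnection: the bond from flavan C4 to the phloroglucinol ring of myristinin D (6). This leads back to 3 and to 5, which reacts as its C4 cation / p-quinone methide, released under 470 nm light. C2 controls C4 (2,4-trans).
4. Ring order: no ring is built, because all five rings are purchased. The only new C–C bonds are aryl–acyl (first) and C4–aryl (last).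

Assumption: 9-phenylnonanoic acid, licorice-derived (2S)-liquiritigenin and the achiral merocyanine photoacid 7 are treated as catalogue items. The ee of 4 is checked by chiral HPLC before use. If 7 had to be made, it is one condensation of commercial 2,3,3-trimethyl-1-(3-sulfonatopropyl)-3H-indolium inner salt with salicylaldehyde (EtOH, reflux). That would raise the total count to 4 and leave the longest linear sequence unchanged.

**Step 1**
Reactants: 1 phloroglucinol (anhydrous); 2 9-phenylnonanoic acid
Product: 3 1-(2,4,6-trihydroxyphenyl)-9-phenylnonan-1-one
Conditions: BF3·OEt2 (neat, ~6 equiv), 85 °C, 3 h; then 10% aq NaOAc, rt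
Reagents that add atoms: none
Why: This is a BF3-mediated Friedel–Crafts C-acylation (any O-acyl product undergoes Fries rearrangement in situ); phloroglucinol is far more nucleophilic than the terminal phenyl ring, the first acyl group slows a second acylation, the acetate work-up breaks the BF2 chelate, and no stereocentre is involved.

**Step 2**
Reactants: 4 (2S)-liquiritigenin [(2S)-7-hydroxy-2-(4-hydroxyphenyl)chroman-4-one]
Product: 5 (2S,4S)-2-(4-hydroxyphenyl)chroman-4,7-diol (2,4-cis-4',7-dihydroxyflavan-4-ol; any minor 4R epimer is carried along)
Conditions: DIBAL-H (4.2 equiv), THF, −78 → −40 °C; aq Rochelle salt (pH 7–8); used crude, no silica gel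
Reagents that add atoms: none
Why: This is a 1,2-hydride reduction of the aryl ketone in which both phenols are first capped as covalent aluminium phenoxides, so no free phenoxide or alkoxide base is present to racemise C2 by retro-oxa-Michael opening to the chalcone; axial hydride delivery gives mainly the cis (4S) carbinol, whose configuration does not matter because C4 is planarised in Step 3.

**Step 3**
Reactants: 3 acylphloroglucinol (2.0 equiv, excess recovered); 5 flavan-4-ol
Product: 6 (+)-myristinin D, 1-{3-[(2S,4R)-7-hydroxy-2-(4-hydroxyphenyl)chroman-4-yl]-2,4,6-trihydroxyphenyl}-9-phenylnonan-1-one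
Conditions: merocyanine photoacid 7 (2 × 5 mol % relative to 5), MeCN/H2O 4:1 (0.05 M in 3), Ar, 470 nm LEDs, 20 °C; 5 added by syringe pump over 4 h, 12–24 h total; lamp off 15 min, then concentrate and chromatograph
Reagents that add atoms: none (H2O is lost)
Why: Proposed new method: a blue-light-gated dehydrative Friedel–Crafts arylation, in which 470 nm light is absorbed only by achiral 7, whose E→Z isomerisation and spirocyclisation release its phenolic proton as free H3O+ (light-on pH about 2.5–3, at least 100 times less acidic in the dark), this proton ionises the C4–OH of 5 with push from the para 7-OH and ortho O1 to give the planar C4 cation ⇌ p-quinone methide, a free ring CH of 3 (C3 and C5 are equivalent, so one regioisomer) attacks pseudo-axially on the half-chair that keeps the C2 aryl equatorial, which puts the new bond anti to that aryl and sets 4R (2,4-trans) under kinetic control because the product does not re-ionise at this acidity and the acid disappears when the lamp is off, the substrates are transparent at 470 nm so the UV-induced C2–O1 heterolysis that epimerises flavans is avoided, and the closest known reaction types are the thermal acid-catalysed flavan-4-ol/phloroglucinol condensation and the use of metastable merocyanine photoacids for pH switching and C–O bond chemistry, which has not been extended to C–C bond formation.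

**Stereochemical ledger:** C2 (S) is bought in 4 and is never ionised or exposed to base. C4 (R) is set in Step 3 under control of C2.

**Mass balance:** C21H26O4 (3) + C15H14O4 (5) − H2O = C36H38O7 (6).

**Compound list**
1 | phloroglucinol | Oc1cc(O)cc(O)c1 | starting material
2 | 9-phenylnonanoic acid | OC(=O)CCCCCCCCc1ccccc1 | starting material
3 | 1-(2,4,6-trihydroxyphenyl)-9-phenylnonan-1-one | O=C(CCCCCCCCc1ccccc1)c1c(O)cc(O)cc1O | intermediate
4 | (2S)-liquiritigenin (source of chirality) | O=C1C[C@@H](c2ccc(O)cc2)Oc2cc(O)ccc12 | starting material
5 | (2S,4S)-4',7-dihydroxyflavan-4-ol | O[C@H]1C[C@@H](c2ccc(O)cc2)Oc2cc(O)ccc12 | intermediate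
6 | (+)-myristinin D (2S,4R) | O=C(CCCCCCCCc1ccccc1)c1c(O)cc(O)c([C@@H]2C[C@@H](c3ccc(O)cc3)Oc3cc(O)ccc32)c1O | target
7 | merocyanine metastable photoacid, 2-[(E)-2-(2-hydroxyphenyl)vinyl]-3,3-dimethyl-1-(3-sulfonatopropyl)-3H-indolium inner salt (achiral catalyst for Step 3, contributes no atoms to 6) | CC1(C)c2ccccc2[N+](CCCS(=O)(=O)[O-])=C1/C=C/c1ccccc1O | starting material

**Total step count:** 3. **Longest linear sequence:** 2 (4 → 5 → 6, or 1/2 → 3 → 6).

**Steps most likely to fail**
1. Step 3 (the proposed new step).
   - Risks:
     - The light-on acidity may be too low for a useful rate.
     - 5 may self-condense through its own A ring.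
     - 6 may be alkylated a second time at its remaining phloroglucinol CH. Excess 3 and slow addition of 5 are there to limit this.
     - 7 may hydrolyse during the run.
     - The trans:cis ratio may be modest, in which case the cis isomer is removed by chromatography or RP-HPLC.
   - Fallback (known chemistry): convert 5 into the 4-benzylsulfanylflavan (BnSH, AcOH). Couple it with 3 by thiophilic activation with AgBF4 in THF at 0 °C, the established neutral C4-cation method for free-phenolic flavans. The same C2-controlled trans attack applies. This adds one step.
2. Step 2.
   - Risks: partial loss of ee at C2, over-reduction to the flavan, and decomposition of the acid-labile p-hydroxybenzylic alcohol on isolation.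
   - Fallback: protect first with TBSCl/imidazole to give bis-TBS-4, then reduce with NaBH4/CeCl3. The resulting carbinol can be chromatographed, is configurationally safe, and still ionises at C4. Remove the silyl groups after coupling with Et3N·3HF. This adds two steps.
3. Step 1.
   - Risks: diacylation, persistent O-acyl or BF2-chelate material, and a moderate yield.
   - Fallback: acylate 1,3,5-trimethoxybenzene with 9-phenylnonanoyl chloride/AlCl3, which gives clean mono-ketone formation. Then carry out global demethylation with BBr3 to reach 3.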